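**Strategy.** The tridepside is cut at the B–C ester. The carbonyl carbon on ring C C1, crowded between the C2 oxygen and the C6 methyl group, and its bond to the oxygen on ring B C4 both come from carbon monoxide, so the hindered ring C acid is never needed. One palladium-catalysed aryloxycarbonylation joins a ring C aryl iodide, CO and the free C4 phenol of an A–B depside, forming the aryl–carbonyl and carbonyl–oxygen bonds together. The iodide carries the future C2 hydroxyl as a benzyl ether; the A–B partner keeps its chelated ring B C2 hydroxyl free. One hydrogenolysis then gives the target.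

Key step: step 11

Remark on the chemistry: the target has no stereocentre and no configurationally stable axis, so it is achiral and no enantiocontrol is required. The commercial starting materials are 3-methoxy-5-methylphenol, methyl orsellinate and carbon monoxide.

**Ring C iodide**

Step 1
Reactants: 1 3-methoxy-5-methylphenol
Product: 2 3-methoxy-5-methylphenyl acetate
Conditions: Ac2O, pyridine, cat. DMAP, CH2Cl2, 0 °C → rt
Reagents that add atoms: acetic anhydride, CC(=O)OC(C)=O
Why: O-Acetylation of a phenol (nucleophilic acyl substitution) is routine and turns the hydroxyl from the strongest into a weak ring activator, so that the methoxy group alone steers the next substitution.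

Step 2
Reactants: 2 3-methoxy-5-methylphenyl acetate
Product: 3 2-iodo-5-methoxy-3-methylphenyl acetate
Conditions: NIS (1.05 equiv), cat. TFA, MeCN, rt, dark
Reagents that add atoms: N-iodosuccinimide, O=C1CCC(=O)N1I
Why: Electrophilic aromatic iodination with acid-activated NIS should enter para to the methoxy group, at the carbon between the acetoxy and methyl groups, because OMe is the strongest donor and para attack is preferred over its two ortho sites.

Step 3
Reactants: 3 2-iodo-5-methoxy-3-methylphenyl acetate
Product: 5 1-(benzyloxy)-2-iodo-5-methoxy-3-methylbenzene, via 2-iodo-5-methoxy-3-methylphenol 4 (not isolated)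
Conditions: K2CO3, MeOH, rt; evaporate; then BnBr, DMF, rt
Reagents that add atoms: benzyl bromide, BrCc1ccccc1
Why: Methanolysis of the aryl acetate (transesterification) liberates the phenoxide, which is O-benzylated in the same flask by Williamson ether synthesis; the aryl iodide is inert to both operations.

**Ring A phenol**

Step 4
Reactants: 6 methyl 2,4-dihydroxy-6-methylbenzoate (methyl orsellinate)
Product: 7 methyl 4-(benzyloxy)-2-hydroxy-6-methylbenzoate
Conditions: BnBr (1.05 equiv), K2CO3, acetone, reflux
Reagents that add atoms: benzyl bromide, BrCc1ccccc1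
Why: Williamson etherification under a weak base should take place only at the 4-OH, because the 2-OH is less acidic and held in a hydrogen bond to the ester carbonyl.

Step 5
Reactants: 7 methyl 4-(benzyloxy)-2-hydroxy-6-methylbenzoate
Product: 8 methyl 4-(benzyloxy)-2-methoxy-6-methylbenzoate
Conditions: MeI (excess), K2CO3, DMF, 50 °C
Reagents that add atoms: iodomethane, CI
Why: Williamson O-methylation of the remaining chelated phenol proceeds once a polar aprotic solvent, excess halide and gentle heating are used.

Step 6
Reactants: 8 methyl 4-(benzyloxy)-2-methoxy-6-methylbenzoate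
Product: 9 methyl 4-hydroxy-2-methoxy-6-methylbenzoate
Conditions: H2 (1 atm), 10% Pd/C, EtOAc, rt
Reagents that add atoms: none
Why: Catalytic hydrogenolysis cleaves the benzyl aryl ether and leaves the methyl ester and methyl ether untouched.

**Ring B acid**

Step 7
Reactants: 6 methyl 2,4-dihydroxy-6-methylbenzoate
Product: 10 methyl 2,4-bis(benzyloxy)-6-methylbenzoate
Conditions: BnBr (2.5 equiv), K2CO3, DMF, 60 °C
Reagents that add atoms: benzyl bromide, BrCc1ccccc1
Why: Exhaustive Williamson benzylation in DMF with excess halide and heat alkylates the chelated 2-OH as well as the 4-OH.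

Step 8
Reactants: 10 methyl 2,4-bis(benzyloxy)-6-methylbenzoate
Product: 11 2,4-bis(benzyloxy)-6-methylbenzoic acid
Conditions: KOH, DMSO/H2O (4:1), 90 °C; then aq. HCl, 0 °C
Reagents that add atoms: potassium hydroxide, [K+].[OH-]
Why: Saponification of the di-ortho-substituted methyl ester needs poorly solvated hydroxide in hot aqueous DMSO, conditions that benzyl aryl ethers tolerate; cold acidification avoids decarboxylation.

**A–B depside**

Step 9
Reactants: 11 2,4-bis(benzyloxy)-6-methylbenzoic acid; 9 methyl 4-hydroxy-2-methoxy-6-methylbenzoate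
Product: 13 methyl 4-{[2,4-bis(benzyloxy)-6-methylbenzoyl]oxy}-2-methoxy-6-methylbenzoate, via 2,4-bis(benzyloxy)-6-methylbenzoyl trifluoroacetate 12 (not isolated)
Conditions: TFAA, toluene, 0 °C → rt
Reagents that add atoms: none
Why: Mixed-anhydride esterification: the acyl trifluoroacetate of the electron-rich hindered acid (or the acylium ion it releases) acylates the only phenol of 9, the classical way to aryl orsellinates (depsides).

Step 10
Reactants: 13 methyl 4-{[2,4-bis(benzyloxy)-6-methylbenzoyl]oxy}-2-methoxy-6-methylbenzoate
Product: 14 methyl 4-[(2,4-dihydroxy-6-methylbenzoyl)oxy]-2-methoxy-6-methylbenzoate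
Conditions: H2 (1 atm), 10% Pd/C, EtOAc, rt
Reagents that add atoms: none
Why: Hydrogenolysis removes both benzyl ethers, while the aryl ester and the methyl ester, which have no benzylic C–O bond, should survive in a non-nucleophilic solvent.

**Key coupling and end game**

Step 11
Reactants: 5 1-(benzyloxy)-2-iodo-5-methoxy-3-methylbenzene (1.2 equiv); 14 methyl 4-[(2,4-dihydroxy-6-methylbenzoyl)oxy]-2-methoxy-6-methylbenzoate; 15 carbon monoxide
Product: 16 methyl 4-[(4-{[2-(benzyloxy)-4-methoxy-6-methylbenzoyl]oxy}-2-hydroxy-6-methylbenzoyl)oxy]-2-methoxy-6-methylbenzoate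
Conditions: Pd(OAc)2 (5 mol %), Xantphos (7.5 mol %), Et3N, CO (1–3 bar), 4 Å MS, toluene, 90 °C
Reagents that add atoms: none
Why: Pd(0) adds oxidatively into the C–I bond of 5, CO inserts into the crowded aryl–Pd bond (insertion eases the strain of the doubly ortho-substituted arylpalladium), and the ring B C4 phenoxide of 14, formed with Et3N, is taken up by the aroylpalladium so that reductive elimination releases the aryl ester and Pd(0). The closest known reaction type is the palladium-catalysed aryloxycarbonylation of aryl iodides with phenols (Heck-type carbonylation), run here with the wide-bite-angle ligand Xantphos, which operates at low CO pressure and favours the C–O-forming reductive elimination. No ring is closed and no stereocentre is created; the two new skeletal bonds are C1(ring C)–C(=O) and C(=O)–O–C4(ring B). The step needs site selectivity between the two phenols of 14: the C4 hydroxyl is the more acidic and unhindered one, whereas the C2 hydroxyl is locked in a hydrogen bond to the adjacent ester carbonyl and shielded by it, so only the C4 oxygen should be aroylated. It also needs both existing ester links to survive, which the non-nucleophilic amine base, the exclusion of water and the di-ortho substitution of each aryl ester carbonyl should secure. A small excess of the iodide is used so that the more valuable depside is fully consumed.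

Step 12
Reactants: 16 methyl 4-[(4-{[2-(benzyloxy)-4-methoxy-6-methylbenzoyl]oxy}-2-hydroxy-6-methylbenzoyl)oxy]-2-methoxy-6-methylbenzoate
Product: 17 methyl 4-({2-hydroxy-4-[(2-hydroxy-4-methoxy-6-methylbenzoyl)oxy]-6-methylbenzoyl}oxy)-2-methoxy-6-methylbenzoate (target)
Conditions: H2 (1 atm), 10% Pd/C, EtOAc, rt
Reagents that add atoms: none
Why: Heterogeneous hydrogenolysis cleaves only the single benzylic C–O bond; the three ester groups and the two aryl methyl ethers are not benzylic and should remain intact in ethyl acetate.

**Compound list**

1 | 3-methoxy-5-methylphenol | COc1cc(C)cc(O)c1 | starting material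
2 | 3-methoxy-5-methylphenyl acetate | COc1cc(C)cc(OC(C)=O)c1 | intermediate
3 | 2-iodo-5-methoxy-3-methylphenyl acetate | COc1cc(C)c(I)c(OC(C)=O)c1 | intermediate
4 | 2-iodo-5-methoxy-3-methylphenol (not isolated) | COc1cc(C)c(I)c(O)c1 | intermediate
5 | 1-(benzyloxy)-2-iodo-5-methoxy-3-methylbenzene | COc1cc(C)c(I)c(OCc2ccccc2)c1 | intermediate
6 | methyl 2,4-dihydroxy-6-methylbenzoate | COC(=O)c1c(C)cc(O)cc1O | starting material
7 | methyl 4-(benzyloxy)-2-hydroxy-6-methylbenzoate | COC(=O)c1c(C)cc(OCc2ccccc2)cc1O | intermediate
8 | methyl 4-(benzyloxy)-2-methoxy-6-methylbenzoate | COC(=O)c1c(C)cc(OCc2ccccc2)cc1OC | intermediate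
9 | methyl 4-hydroxy-2-methoxy-6-methylbenzoate | COC(=O)c1c(C)cc(O)cc1OC | intermediate
10 | methyl 2,4-bis(benzyloxy)-6-methylbenzoate | COC(=O)c1c(C)cc(OCc2ccccc2)cc1OCc1ccccc1 | intermediate
11 | 2,4-bis(benzyloxy)-6-methylbenzoic acid | Cc1cc(OCc2ccccc2)cc(OCc2ccccc2)c1C(=O)O | intermediate
12 | 2,4-bis(benzyloxy)-6-methylbenzoyl trifluoroacetate (not isolated) | Cc1cc(OCc2ccccc2)cc(OCc2ccccc2)c1C(=O)OC(=O)C(F)(F)F | intermediate
13 | methyl 4-{[2,4-bis(benzyloxy)-6-methylbenzoyl]oxy}-2-methoxy-6-methylbenzoate | COC(=O)c1c(C)cc(OC(=O)c2c(C)cc(OCc3ccccc3)cc2OCc2ccccc2)cc1OC | intermediate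
14 | methyl 4-[(2,4-dihydroxy-6-methylbenzoyl)oxy]-2-methoxy-6-methylbenzoate | COC(=O)c1c(C)cc(OC(=O)c2c(C)cc(O)cc2O)cc1OC | intermediate
15 | carbon monoxide | [C-]#[O+] | starting material
16 | methyl 4-[(4-{[2-(benzyloxy)-4-methoxy-6-methylbenzoyl]oxy}-2-hydroxy-6-methylbenzoyl)oxy]-2-methoxy-6-methylbenzoate | COC(=O)c1c(C)cc(OC(=O)c2c(C)cc(OC(=O)c3c(C)cc(OC)cc3OCc3ccccc3)cc2O)cc1OC | intermediate
17 | methyl 4-({2-hydroxy-4-[(2-hydroxy-4-methoxy-6-methylbenzoyl)oxy]-6-methylbenzoyl}oxy)-2-methoxy-6-methylbenzoate | COC(=O)c1c(C)cc(OC(=O)c2c(C)cc(OC(=O)c3c(C)cc(OC)cc3O)cc2O)cc1OC | target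

Total step count: 12. Longest linear sequence: 7 steps (steps 4, 5, 6, 9, 10, 11, 12).

**Steps most likely to fail**

Step 11. Oxidative addition or CO insertion at the doubly ortho-substituted ring may be slow, so that proto-deiodination or hydroxycarbonylation by traces of water takes over. Prolonged heating with base may also cause acyl migration between phenol oxygens. The fallback abandons the carbonylation and makes the ester bond classically. It sets out from 5: iodine–magnesium exchange (iPrMgCl·LiCl, THF, −20 °C) should give [2-(benzyloxy)-4-methoxy-6-methylphenyl]magnesium chloride F1. Quenching with CO2 gives 2-(benzyloxy)-4-methoxy-6-methylbenzoic acid F2. With TFAA in toluene, F2 is converted into 2-(benzyloxy)-4-methoxy-6-methylbenzoyl trifluoroacetate F3, which should acylate the unchelated C4 hydroxyl of 14 selectively. The fallback returns to the route at 16.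

Step 2. Iodination may occur at the other methyl-flanked position or between the two oxygens, or go on to di-iodination. The fallback fixes the substitution pattern with a carboxyl group and installs iodine by ipso substitution. It sets out from 6: selective 4-O-methylation (MeI 1.05 equiv, K2CO3, acetone) gives methyl 2-hydroxy-4-methoxy-6-methylbenzoate F4. Benzylation (BnBr, K2CO3, DMF, 60 °C) gives methyl 2-(benzyloxy)-4-methoxy-6-methylbenzoate F5. Saponification (KOH, aqueous DMSO, 90 °C) gives 2-(benzyloxy)-4-methoxy-6-methylbenzoic acid F6, the same acid as F2. Transition-metal-free decarboxylative ipso-iodination (I2, K3PO4, MeCN, 100 °C), a reaction type known for electron-rich ortho-alkoxybenzoic acids, should then give the iodide. The fallback returns to the route at 5.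

Step 9. Shielding of the carbonyl may leave acylation incomplete, and the strongly acidic medium may cause loss of the ortho benzyl ether or C-acylation of an electron-rich ring. The fallback replaces acid-promoted mixed-anhydride activation by a discrete acyl halide used under basic nucleophilic catalysis. It sets out from 11: oxalyl chloride and cat. DMF in CH2Cl2 give 2,4-bis(benzyloxy)-6-methylbenzoyl chloride F7. F7 is then added to phenol 9 with Et3N and DMAP in CH2Cl2. The fallback returns to the route at 13.

**Further compounds**

F1 | step 11 | [2-(benzyloxy)-4-methoxy-6-methylphenyl]magnesium chloride | COc1cc(C)c([Mg]Cl)c(OCc2ccccc2)c1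
F2 | step 11 | 2-(benzyloxy)-4-methoxy-6-methylbenzoic acid | COc1cc(C)c(C(=O)O)c(OCc2ccccc2)c1
F3 | step 11 | 2-(benzyloxy)-4-methoxy-6-methylbenzoyl trifluoroacetate | COc1cc(C)c(C(=O)OC(=O)C(F)(F)F)c(OCc2ccccc2)c1
F4 | step 2 | methyl 2-hydroxy-4-methoxy-6-methylbenzoate | COC(=O)c1c(C)cc(OC)cc1O
F5 | step 2 | methyl 2-(benzyloxy)-4-methoxy-6-methylbenzoate | COC(=O)c1c(C)cc(OC)cc1OCc1ccccc1
F6 | step 2 | 2-(benzyloxy)-4-methoxy-6-methylbenzoic acid | COc1cc(C)c(C(=O)O)c(OCc2ccccc2)c1
F7 | step 9 | 2,4-bis(benzyloxy)-6-methylbenzoyl chloride | Cc1cc(OCc2ccccc2)cc(OCc2ccccc2)c1C(=O)Cl
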